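## Retrosynthetic overview

1. Target ⇐ (chloride demethylation, desilylation) O‑methyl bis‑silyl tetracycle ⇐ one‑flask oxidation and double intramolecular Diels–Alder reaction of an acyclic 3‑acyl‑5‑methylene tetronate hexaene, mirroring the presumed biosynthetic order.
2. Ring order in that flask: rings A and B of the trans‑decalin first (bonds C4–C13 and C5–C10), then the spiro‑cyclohexene and the 11‑membered carbocycle together (bonds C21–C24 and C18–C25). The tetronate ring is bought as methyl tetronate.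
3. Acyclic precursor ⇐ 3‑lithio‑4‑methoxy‑5‑methylenefuranone + C3–C23 hexaenal ⇐ Wittig (C4=C5), ester half‑reduction, Negishi coupling (C11–C12).
4. C5–C11 alkyne with the C7–C9 anti,anti triad ⇐ auxiliary anti‑aldol, Claisen condensation, 1,3‑syn reduction.
5. C12–C23 tetraenyl iodide ⇐ ylide alkylation and Z‑Wittig (C15=C16) of a dienyl bromide with (E)‑4‑iodobut‑3‑enal.

Locants used below: C1 lactone carbonyl, C2, C3 acyl carbon, C4 (methyl) to C23 (end of the ethyl group) along the chain, C24 ring CH2 (former exo‑methylene), C25 spiro carbon, C26 tetronate C–O carbon. The target is (4R,5R,7S,8S,9R,10S,13R,18R,21R,25S,15Z).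

Assumption: the MgBr2‑catalysed anti‑aldol of N‑propanoyl thiazolidinethiones uses the same enolate face as the boron syn‑aldol of that auxiliary, so the (R)‑auxiliary gives the (2R,3S) adduct 17; if the sense is the reverse, the (S)‑auxiliary is used and nothing else changes.

Assumption: 2, 10, 15, 16, 29, 31 and 32 are taken as catalogue compounds.

## Route

Step 1
Reactants: 1 (E)-2-methylpent-2-enal; 2 ethyl 2-(triphenylphosphoranylidene)propanoate
Product: 3 ethyl (2E,4E)-2,4-dimethylhepta-2,4-dienoate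
Conditions: toluene, 90 °C
Reagents that add atoms: none
Why: Wittig olefination with a stabilised ylide gives the E‑trisubstituted C18=C19 alkene (>95:5) beside the E‑alkene already in 1; no stereocentre.

Step 2
Reactants: 3 ethyl (2E,4E)-2,4-dimethylhepta-2,4-dienoate
Product: 4 (2E,4E)-2,4-dimethylhepta-2,4-dien-1-ol
Conditions: iBu2AlH (2.2 equiv), CH2Cl2, −78 → 0 °C
Reagents that add atoms: none
Why: aluminium hydride 1,2‑reduction of the conjugated ester to the allylic alcohol leaves the diene geometry untouched.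

Step 3
Reactants: 4 (2E,4E)-2,4-dimethylhepta-2,4-dien-1-ol
Product: 5 (2E,4E)-1-bromo-2,4-dimethylhepta-2,4-diene
Conditions: PBr3 (0.4 equiv), Et2O, 0 °C; used crude
Reagents that add atoms: phosphorus tribromide, BrP(Br)Br
Why: bromination of a primary allylic alcohol through its phosphite ester (SN2); the conjugated primary bromide is also the thermodynamic allylic isomer.

Step 4
Reactants: 6 but-3-yn-1-ol
Product: 8 (E)-4-iodobut-3-en-1-ol, via O,C-bis(zirconocene) butenol 7 (not isolated)
Conditions: Cp2Zr(H)Cl (2.2 equiv), THF, rt; then I2, 0 °C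
Reagents that add atoms: iodine, II
Why: hydrozirconation (syn addition, zirconium on the terminal carbon; the first equivalent is consumed by the hydroxyl) and iodinolysis with retention give only the E‑vinyl iodide.

Step 5
Reactants: 8 (E)-4-iodobut-3-en-1-ol
Product: 9 (E)-4-iodobut-3-enal
Conditions: Dess–Martin periodinane, CH2Cl2, 0 °C; used at once
Reagents that add atoms: none
Why: Dess–Martin oxidation is mild and non‑basic, so the β,γ‑unsaturated aldehyde is not drawn into conjugation.

Step 6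
Reactants: 5 (2E,4E)-1-bromo-2,4-dimethylhepta-2,4-diene; 10 methyltriphenylphosphonium bromide; 9 (E)-4-iodobut-3-enal
Product: 14 (1E,4Z,7E,9E)-1-iodo-7,9-dimethyldodeca-1,4,7,9-tetraene, via methylenetriphenylphosphorane 11 (not isolated), via homoallylic phosphonium bromide 12 (not isolated), via homoallylic ylide 13 (not isolated)
Conditions: 10, NaN(SiMe3)2, THF, 0 °C; 5, −78 °C → rt; NaN(SiMe3)2, −78 °C; 9, −78 °C → rt
Reagents that add atoms: none
Why: C‑alkylation of the methylene ylide by the allylic bromide, then lithium‑free Wittig olefination of the resulting non‑stabilised ylide, which gives the Z‑alkene (C15=C16) kinetically; the E‑iodide and E,E‑diene are carried through unchanged.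

Step 7
Reactants: 15 (R)-4-benzyl-3-propanoyl-1,3-thiazolidine-2-thione; 16 3-(trimethylsilyl)prop-2-ynal
Product: 17 (R)-4-benzyl-3-[(2R,3S)-2-methyl-5-(trimethylsilyl)-3-(trimethylsilyloxy)pent-4-ynoyl]-1,3-thiazolidine-2-thione
Conditions: MgBr2·OEt2 (10 mol %), Et3N, Me3SiCl, EtOAc, rt
Reagents that add atoms: chlorotrimethylsilane, C[Si](C)(C)Cl
Why: magnesium‑halide‑catalysed direct anti‑aldol reaction of an N‑acylthiazolidinethione (Evans): the benzyl group of the auxiliary blocks one enolate face (sets C8) and the boat‑like transition state gives the anti C8/C9 relationship, while silylation of the aldolate releases the catalyst.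

Step 8
Reactants: 17 (R)-4-benzyl-3-[(2R,3S)-2-methyl-5-(trimethylsilyl)-3-(trimethylsilyloxy)pent-4-ynoyl]-1,3-thiazolidine-2-thione; 18 methyl acetate
Product: 21 methyl (4R,5S)-5-hydroxy-4-methyl-3-oxo-7-(trimethylsilyl)hept-6-ynoate, via lithium enolate of methyl acetate 19 (not isolated), via O-trimethylsilyl keto ester 20 (not isolated)
Conditions: LiN(iPr)2, 18, THF, −78 °C; then 17, −78 °C; 1 M HCl work‑up
Reagents that add atoms: none
Why: crossed Claisen condensation in which the ester enolate displaces the thiazolidinethione from the activated exocyclic carbonyl; the β‑keto ester is held as its enolate, which protects C8 from epimerisation, and the acid work‑up hydrolyses the O–SiMe3 ether.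

Step 9
Reactants: 21 methyl (4R,5S)-5-hydroxy-4-methyl-3-oxo-7-(trimethylsilyl)hept-6-ynoate
Product: 23 methyl (3S,4S,5S)-3,5-dihydroxy-4-methylhept-6-ynoate, via silylalkyne diol 22 (not isolated)
Conditions: Et2BOMe, NaBH4, THF–MeOH (4:1), −78 °C; then K2CO3, MeOH, rt
Reagents that add atoms: none
Why: Narasaka–Prasad reduction, in which hydride adds axially to the six‑membered boron chelate of the β‑hydroxy ketone and gives the 1,3‑syn diol (sets C7 and completes the anti,anti triad); basic methanol then cleaves the alkynyl C–Si bond.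

Step 10
Reactants: 23 methyl (3S,4S,5S)-3,5-dihydroxy-4-methylhept-6-ynoate
Product: 24 methyl (3S,4S,5S)-4-methyl-3,5-bis(triethylsilyloxy)hept-6-ynoate
Conditions: Et3SiOTf, 2,6‑lutidine, CH2Cl2, −78 → 0 °C
Reagents that add atoms: triethylsilyl trifluoromethanesulfonate, CC[Si](CC)(CC)OS(=O)(=O)C(F)(F)F
Why: silyl ether formation (silyl triflate, hindered base) protects both carbinols as acyclic ethers, which can both sit equatorial in the later decalin‑forming transition state.

Step 11
Reactants: 24 methyl (3S,4S,5S)-4-methyl-3,5-bis(triethylsilyloxy)hept-6-ynoate; 14 (1E,4Z,7E,9E)-1-iodo-7,9-dimethyldodeca-1,4,7,9-tetraene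
Product: 27 methyl (3S,4S,5R,6E,8E,11Z,14E,16E)-4,14,16-trimethyl-3,5-bis(triethylsilyloxy)nonadeca-6,8,11,14,16-pentaenoate, via alkenylzirconocene chloride 25 (not isolated), via alkenylzinc chloride 26 (not isolated)
Conditions: Cp2Zr(H)Cl (1.2 equiv), THF, rt; then ZnCl2, 14, Pd(PPh3)4 (5 mol %), rt
Reagents that add atoms: none
Why: hydrozirconation of the terminal alkyne (syn, zirconium terminal) then Negishi cross‑coupling by way of the alkenylzinc; both partners keep their E geometry, giving the E,E C10–C13 diene without touching the skipped Z‑alkene.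

Step 12
Reactants: 27 methyl (3S,4S,5R,6E,8E,11Z,14E,16E)-4,14,16-trimethyl-3,5-bis(triethylsilyloxy)nonadeca-6,8,11,14,16-pentaenoate
Product: 28 (3S,4S,5R,6E,8E,11Z,14E,16E)-4,14,16-trimethyl-3,5-bis(triethylsilyloxy)nonadeca-6,8,11,14,16-pentaenal
Conditions: iBu2AlH (1.1 equiv), CH2Cl2, −78 °C
Reagents that add atoms: none
Why: half‑reduction of the ester with iBu2AlH: the tetrahedral aluminium hemiacetal is stable at −78 °C and collapses to the aldehyde only on work‑up; no stereocentre is affected.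

Step 13
Reactants: 28 (3S,4S,5R,6E,8E,11Z,14E,16E)-4,14,16-trimethyl-3,5-bis(triethylsilyloxy)nonadeca-6,8,11,14,16-pentaenal; 29 2-(triphenylphosphoranylidene)propanal
Product: 30 (2E,5S,6S,7R,8E,10E,13Z,16E,18E)-2,6,16,18-tetramethyl-5,7-bis(triethylsilyloxy)henicosa-2,8,10,13,16,18-hexaenal
Conditions: toluene, 70 °C
Reagents that add atoms: none
Why: Wittig olefination with the stabilised formyl ylide gives the E‑configured C4=C5 enal; the moderate temperature keeps the trienal from cyclising prematurely.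

Step 14
Reactants: 31 4-methoxyfuran-2(5H)-one; 32 N,N-dimethylmethyleneiminium iodide
Product: 36 4-methoxy-5-methylidenefuran-2(5H)-one, via lithium 4-methoxyfuran-2-olate 33 (not isolated), via Mannich base 34 (not isolated), via trimethylammonium iodide 35 (not isolated)
Conditions: LiN(iPr)2, THF, −78 °C; 32, → rt; MeI, rt; evaporate; DBU, CH2Cl2, 0 °C
Reagents that add atoms: none
Why: Mannich reaction of the C5 lithium dienolate of methyl tetronate, then quaternisation and E1cB (Hofmann‑type) elimination give the exocyclic methylene; no stereocentre.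

Step 15
Reactants: 36 4-methoxy-5-methylidenefuran-2(5H)-one; 30 (2E,5S,6S,7R,8E,10E,13Z,16E,18E)-2,6,16,18-tetramethyl-5,7-bis(triethylsilyloxy)henicosa-2,8,10,13,16,18-hexaenal
Product: 38 3-[(2E,5S,6S,7R,8E,10E,13Z,16E,18E)-1-hydroxy-2,6,16,18-tetramethyl-5,7-bis(triethylsilyloxy)henicosa-2,8,10,13,16,18-hexaen-1-yl]-4-methoxy-5-methylidenefuran-2(5H)-one (both carbinol epimers), via 3-lithio tetronate 37 (not isolated)
Conditions: LiN(iPr)2, THF, −78 °C; then 30, −78 °C; H2O
Reagents that add atoms: none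
Why: 1,2‑addition of the C2 vinyllithium of the tetronate to the enal; the new carbinol centre (C3) forms as both epimers, which does not matter because it is oxidised next.

Step 16
Reactants: 38 3-[(2E,5S,6S,7R,8E,10E,13Z,16E,18E)-1-hydroxy-2,6,16,18-tetramethyl-5,7-bis(triethylsilyloxy)henicosa-2,8,10,13,16,18-hexaen-1-yl]-4-methoxy-5-methylidenefuran-2(5H)-one
Product: 41 26-O-methyl 7,9-bis(triethylsilyl) ether of the target (tetracycle; 4R,5R,7S,8S,9R,10S,13R,18R,21R,25S,15Z), via acyclic acyl tetronate 39 (not isolated), via trans-decalin ketone 40 (not isolated)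
Conditions: Dess–Martin periodinane, CH2Cl2, 0 °C → rt; then toluene (1 mM), BHT, 110 °C
Reagents that add atoms: none
Why: Proposed new method: oxidation unmasks the cross‑conjugated enone 39, whose 1,7,9‑decatrien‑3‑one unit undergoes intramolecular Diels–Alder reaction through the endo (ketone under the diene), chair‑tether transition state with both silyloxy groups equatorial and the C8 methyl axial, fixing C4, C5, C10 and C13 of the trans‑decalin 40 from the C7–C9 triad; the C4 acyl tetronate and the C13 side arm are then cis, so on heating the exocyclic C24=C25 dienophile meets the C18–C21 diene in a second, macrocyclising intramolecular Diels–Alder reaction (C21–C24 and C18–C25 bonds, para‑type regiochemistry, tetronate C26 exo and trans to C17 as the short Z‑configured tether demands), setting C18, C21 and C25; the closest known reactions are the thermal intramolecular Diels–Alder reaction of 2‑methyl trienones to trans‑decalins and the macrocyclising Diels–Alder reaction of 5‑methylene tetronates onto terminal dienes, here run in tandem.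

Step 17
Reactants: 41 26-O-methyl 7,9-bis(triethylsilyl) ether of the target
Product: 43 CNP0259772.1 (target), via lithium tetronate 42 (not isolated)
Conditions: LiCl, DMSO, 55 °C; then 1 M HCl, THF, rt
Reagents that add atoms: none
Why: chloride SN2 demethylation of the vinylogous methyl carbonate (the 3‑acyl tetronate is an excellent leaving group), then acid hydrolysis of the two silyl ethers; no stereocentre is touched and the product is the enol tautomer drawn.

## Compound list

1 | (E)-2-methylpent-2-enal | CC/C=C(\C)C=O | starting material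
2 | ethyl 2-(triphenylphosphoranylidene)propanoate | CCOC(=O)C(C)=P(c1ccccc1)(c1ccccc1)c1ccccc1 | starting material
3 | ethyl (2E,4E)-2,4-dimethylhepta-2,4-dienoate | CC/C=C(\C)/C=C(\C)C(=O)OCC | intermediate
4 | (2E,4E)-2,4-dimethylhepta-2,4-dien-1-ol | CC/C=C(\C)/C=C(\C)CO | intermediate
5 | (2E,4E)-1-bromo-2,4-dimethylhepta-2,4-diene | CC/C=C(\C)/C=C(\C)CBr | intermediate
6 | but-3-yn-1-ol | C#CCCO | starting material
7 | (E)-but-3-en-1-ol carrying Cp2Zr(Cl) on C4 and on oxygen | Cl[Zr](C1C=CC=C1)(C1C=CC=C1)/C=C/CCO[Zr](Cl)(C1C=CC=C1)C1C=CC=C1 | intermediate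
8 | (E)-4-iodobut-3-en-1-ol | OCC/C=C/I | intermediate
9 | (E)-4-iodobut-3-enal | O=CC/C=C/I | intermediate
10 | methyltriphenylphosphonium bromide | C[P+](c1ccccc1)(c1ccccc1)c1ccccc1.[Br-] | starting material
11 | methylenetriphenylphosphorane | C=P(c1ccccc1)(c1ccccc1)c1ccccc1 | intermediate
12 | [(3E,5E)-3,5-dimethylocta-3,5-dien-1-yl]triphenylphosphonium bromide | CC/C=C(\C)/C=C(\C)CC[P+](c1ccccc1)(c1ccccc1)c1ccccc1.[Br-] | intermediate
13 | [(3E,5E)-3,5-dimethylocta-3,5-dien-1-ylidene]triphenylphosphorane | CC/C=C(\C)/C=C(\C)CC=P(c1ccccc1)(c1ccccc1)c1ccccc1 | intermediate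
14 | (1E,4Z,7E,9E)-1-iodo-7,9-dimethyldodeca-1,4,7,9-tetraene | CC/C=C(\C)/C=C(\C)C/C=C\C/C=C/I | intermediate
15 | (R)-4-benzyl-3-propanoyl-1,3-thiazolidine-2-thione | CCC(=O)N1[C@H](Cc2ccccc2)CSC1=S | starting material
16 | 3-(trimethylsilyl)prop-2-ynal | C[Si](C)(C)C#CC=O | starting material
17 | (R)-4-benzyl-3-[(2R,3S)-2-methyl-5-(trimethylsilyl)-3-(trimethylsilyloxy)pent-4-ynoyl]-1,3-thiazolidine-2-thione | S=C1SC[C@@H](Cc2ccccc2)N1C(=O)[C@H](C)[C@H](O[Si](C)(C)C)C#C[Si](C)(C)C | intermediate
18 | methyl acetate | COC(C)=O | starting material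
19 | lithium 1-methoxyethenolate (lithium enolate of methyl acetate) | [Li]OC(=C)OC | intermediate
20 | methyl (4R,5S)-4-methyl-3-oxo-7-(trimethylsilyl)-5-(trimethylsilyloxy)hept-6-ynoate | COC(=O)CC(=O)[C@H](C)[C@H](O[Si](C)(C)C)C#C[Si](C)(C)C | intermediate
21 | methyl (4R,5S)-5-hydroxy-4-methyl-3-oxo-7-(trimethylsilyl)hept-6-ynoate | COC(=O)CC(=O)[C@H](C)[C@H](O)C#C[Si](C)(C)C | intermediate
22 | methyl (3S,4S,5S)-3,5-dihydroxy-4-methyl-7-(trimethylsilyl)hept-6-ynoate | COC(=O)C[C@H](O)[C@H](C)[C@H](O)C#C[Si](C)(C)C | intermediate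
23 | methyl (3S,4S,5S)-3,5-dihydroxy-4-methylhept-6-ynoate | COC(=O)C[C@H](O)[C@H](C)[C@H](O)C#C | intermediate
24 | methyl (3S,4S,5S)-4-methyl-3,5-bis(triethylsilyloxy)hept-6-ynoate | COC(=O)C[C@H](O[Si](CC)(CC)CC)[C@H](C)[C@H](O[Si](CC)(CC)CC)C#C | intermediate
25 | E-alkenylzirconocene chloride from 24 (Cp2ZrCl on the terminal alkene carbon, triad unchanged) | COC(=O)C[C@H](O[Si](CC)(CC)CC)[C@H](C)[C@H](O[Si](CC)(CC)CC)/C=C/[Zr](Cl)(C1C=CC=C1)C1C=CC=C1 | intermediate
26 | E-alkenylzinc chloride from 25 (ZnCl on the terminal alkene carbon) | COC(=O)C[C@H](O[Si](CC)(CC)CC)[C@H](C)[C@H](O[Si](CC)(CC)CC)/C=C/[Zn]Cl | intermediate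
27 | methyl (3S,4S,5R,6E,8E,11Z,14E,16E)-4,14,16-trimethyl-3,5-bis(triethylsilyloxy)nonadeca-6,8,11,14,16-pentaenoate | COC(=O)C[C@H](O[Si](CC)(CC)CC)[C@H](C)[C@H](O[Si](CC)(CC)CC)/C=C/C=C/C/C=C\C/C(C)=C/C(C)=C/CC | intermediate
28 | (3S,4S,5R,6E,8E,11Z,14E,16E)-4,14,16-trimethyl-3,5-bis(triethylsilyloxy)nonadeca-6,8,11,14,16-pentaenal | O=CC[C@H](O[Si](CC)(CC)CC)[C@H](C)[C@H](O[Si](CC)(CC)CC)/C=C/C=C/C/C=C\C/C(C)=C/C(C)=C/CC | intermediate
29 | 2-(triphenylphosphoranylidene)propanal | CC(C=O)=P(c1ccccc1)(c1ccccc1)c1ccccc1 | starting material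
30 | (2E,5S,6S,7R,8E,10E,13Z,16E,18E)-2,6,16,18-tetramethyl-5,7-bis(triethylsilyloxy)henicosa-2,8,10,13,16,18-hexaenal | O=C/C(C)=C/C[C@H](O[Si](CC)(CC)CC)[C@H](C)[C@H](O[Si](CC)(CC)CC)/C=C/C=C/C/C=C\C/C(C)=C/C(C)=C/CC | intermediate
31 | 4-methoxyfuran-2(5H)-one (methyl tetronate) | COC1=CC(=O)OC1 | starting material
32 | N,N-dimethylmethyleneiminium iodide (Eschenmoser's salt) | C[N+](C)=C.[I-] | starting material
33 | lithium 4-methoxyfuran-2-olate (C5-lithiated methyl tetronate) | [Li]Oc1cc(OC)co1 | intermediate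
34 | 5-[(dimethylamino)methyl]-4-methoxyfuran-2(5H)-one (racemic) | COC1=CC(=O)OC1CN(C)C | intermediate
35 | [(3-methoxy-5-oxo-2,5-dihydrofuran-2-yl)methyl]trimethylammonium iodide (racemic) | COC1=CC(=O)OC1C[N+](C)(C)C.[I-] | intermediate
36 | 4-methoxy-5-methylidenefuran-2(5H)-one | COC1=CC(=O)OC1=C | intermediate
37 | 3-lithio-4-methoxy-5-methylidenefuran-2(5H)-one | COC1=C([Li])C(=O)OC1=C | intermediate
38 | 3-[(2E,5S,6S,7R,8E,10E,13Z,16E,18E)-1-hydroxy-2,6,16,18-tetramethyl-5,7-bis(triethylsilyloxy)henicosa-2,8,10,13,16,18-hexaen-1-yl]-4-methoxy-5-methylidenefuran-2(5H)-one, both carbinol epimers | COC1=C(C(O)/C(C)=C/C[C@H](O[Si](CC)(CC)CC)[C@H](C)[C@H](O[Si](CC)(CC)CC)/C=C/C=C/C/C=C\C/C(C)=C/C(C)=C/CC)C(=O)OC1=C | intermediate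
39 | 3-[(2E,5S,6S,7R,8E,10E,13Z,16E,18E)-2,6,16,18-tetramethyl-5,7-bis(triethylsilyloxy)henicosa-2,8,10,13,16,18-hexaenoyl]-4-methoxy-5-methylidenefuran-2(5H)-one | COC1=C(C(=O)/C(C)=C/C[C@H](O[Si](CC)(CC)CC)[C@H](C)[C@H](O[Si](CC)(CC)CC)/C=C/C=C/C/C=C\C/C(C)=C/C(C)=C/CC)C(=O)OC1=C | intermediate
40 | 4-methoxy-5-methylidene-3-acylfuran-2(5H)-one whose acyl group is the trans-fused octalin (4R,5R,7S,8S,9R,10S,13R): C4 quaternary methyl carbon bearing the ketone, C7 and C9 OSiEt3 equatorial, C8 methyl axial, C11=C12 alkene, C13 bearing the (2Z,5E,7E)-5,7-dimethyldeca-2,5,7-trien-1-yl arm cis to the ketone | COC1=C(C(=O)[C@@]2(C)[C@@H]3C[C@H](O[Si](CC)(CC)CC)[C@H](C)[C@H](O[Si](CC)(CC)CC)[C@H]3C=C[C@H]2C/C=C\C/C(C)=C/C(C)=C/CC)C(=O)OC1=C | intermediate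
41 | 26-O-methyl 7,9-bis(triethylsilyl) ether of the target: spirotetronate tetracycle, (4R,5R,7S,8S,9R,10S,13R,18R,21R,25S,15Z) | CC[C@@H]1C[C@]23OC(=O)C(C(=O)[C@@]4(C)[C@@H]5C[C@H](O[Si](CC)(CC)CC)[C@H](C)[C@H](O[Si](CC)(CC)CC)[C@H]5C=C[C@H]4C/C=C\C[C@]2(C)C=C1C)=C3OC | intermediate
42 | lithium tetronate of the 7,9-bis(triethylsilyl) ether of the target | CC[C@@H]1C[C@]23OC(=O)C(C(=O)[C@@]4(C)[C@@H]5C[C@H](O[Si](CC)(CC)CC)[C@H](C)[C@H](O[Si](CC)(CC)CC)[C@H]5C=C[C@H]4C/C=C\C[C@]2(C)C=C1C)=C3[O-].[Li+] | intermediate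
43 | CNP0259772.1, (4R,5R,7S,8S,9R,10S,13R,18R,21R,25S,15Z) 3-acyl spirotetronic acid | CC[C@@H]1C[C@]23OC(=O)/C(=C(\O)[C@@]4(C)[C@@H]5C[C@H](O)[C@H](C)[C@H](O)[C@H]5C=C[C@H]4C/C=C\C[C@]2(C)C=C1C)C3=O | target

## Count and risks

Total steps: 17. Longest linear sequence: 10 steps (steps 7–13 and 15–17 from 15 and 16; equally steps 1–3, 6, 11–13 and 15–17 from 1).

The three steps most likely to fail:

**Step 16 (tandem cycloaddition).** The risks are the diastereoselectivity of the decalin closure in the presence of the second dienophile, mis‑pairing of the exo‑methylene with the C10–C13 diene, and the facial sense of the macrocyclisation. The fallback sets out from 30. Me2AlCl in CH2Cl2 at −78 °C closes the decalin at the enal stage, before any tetronate is present, to give the trans-decalin aldehyde F1 under Lewis‑acid control of the endo transition state. Addition of 37 then gives the decalin carbinol F2, and Dess–Martin oxidation of F2 comes back to the route at 40, which is heated on its own for the macrocyclising cycloaddition.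

**Step 6 (ylide alkylation and Z‑Wittig).** The risks are over‑alkylation by transylidation and loss of the base‑sensitive β,γ‑unsaturated iodo‑aldehyde 9. The fallback sets out from 13, which is condensed instead with commercial 3‑(tert‑butyldimethylsilyloxy)propanal to give the Z-configured silyl ether F3. Bu4NF gives the homoallylic alcohol F4, Dess–Martin oxidation gives the (3Z)-aldehyde F5, and Takai iodo‑olefination (CrCl2, CHI3, THF, 0 °C) installs the E‑vinyl iodide under non‑basic conditions, coming back to the route at 14.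

**Step 7 (anti‑aldol with an ynal).** The level and sense of induction are unproven for this aldehyde class. The fallback sets out from 16 and replaces the auxiliary aldol and the Claisen step by a catalytic enantioselective vinylogous Mukaiyama aldol. Methyl 3‑oxopentanoate is converted (Me3SiCl/Et3N, then LiN(iPr)2/Me3SiCl) into the bis(trimethylsilyl) dienol ether F6. This adds through its γ‑carbon to 16 under SiCl4 with a chiral bisphosphoramide (anti‑selective open transition state), and acid work‑up comes back to the route at 21.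

## Further compounds

F1 | step 16 | trans-decalin aldehyde: (4R,5R,7S,8S,9R,10S,13R) octalin-4-carbaldehyde with 7,9-bis(triethylsilyloxy), 4,8-dimethyl and the C13 (2Z,5E,7E)-5,7-dimethyldeca-2,5,7-trien-1-yl arm | O=C[C@@]1(C)[C@@H]2C[C@H](O[Si](CC)(CC)CC)[C@H](C)[C@H](O[Si](CC)(CC)CC)[C@H]2C=C[C@H]1C/C=C\C/C(C)=C/C(C)=C/CC
F2 | step 16 | decalin carbinol: adduct of F1 and 37 at the aldehyde carbon, both carbinol epimers | COC1=C(C(O)[C@@]2(C)[C@@H]3C[C@H](O[Si](CC)(CC)CC)[C@H](C)[C@H](O[Si](CC)(CC)CC)[C@H]3C=C[C@H]2C/C=C\C/C(C)=C/C(C)=C/CC)C(=O)OC1=C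
F3 | step 6 | tert-butyl{[(3Z,6E,8E)-6,8-dimethylundeca-3,6,8-trien-1-yl]oxy}dimethylsilane | CC/C=C(\C)/C=C(\C)C/C=C\CCO[Si](C)(C)C(C)(C)C
F4 | step 6 | (3Z,6E,8E)-6,8-dimethylundeca-3,6,8-trien-1-ol | CC/C=C(\C)/C=C(\C)C/C=C\CCO
F5 | step 6 | (3Z,6E,8E)-6,8-dimethylundeca-3,6,8-trienal | CC/C=C(\C)/C=C(\C)C/C=C\CC=O
F6 | step 7 | (3Z)-1-methoxy-1,3-bis(trimethylsilyloxy)penta-1,3-diene | COC(O[Si](C)(C)C)=C/C(O[Si](C)(C)C)=C/C
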